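**Plan**

- Retrosynthetic cuts, in order: (i) the N–CH2 bond of the formamide side chain, back to a vinyl group on C6; (ii) the C8–C8a bond between the ring CH2 and the pyridine carbon next to nitrogen; (iii) both C=C bonds of a 3,3-disubstituted penta-1,4-diene, back to a malonate through diol and dialdehyde; (iv) the C5–C6 bond, by malonate alkylation with 3-picolyl chloride.
- Enabling feature: quaternary C6 carries two two-carbon arms, C7–C8 of the carbocycle and the CH2CH2N chain, and both are vinyl groups in the precursor, which is therefore achiral. C8a–H is the pyridine C–H next to N1 and ortho to the C4a–C5 tether.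
- Forward order: the pyridine ring is bought; the quaternary carbon is assembled open-chain (steps 1–5); the carbocycle (C4a, C5, C6, C7, C8, C8a) closes in step 6; the side chain is completed in steps 7–9.
- Stereochemistry: the single stereocentre, C6 (S), is set in step 6 by a chiral nickel/aluminium catalyst that selects one of two enantiotopic vinyl groups. It is an all-carbon quaternary centre and cannot epimerise afterwards.

Key step: step 6

Remark on the chemistry: the stereocentre is read as (S) from the SMILES. The sense of induction of the ligand in step 6 cannot be predicted; the ligand enantiomer that favours the (S)-product would be used.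

**Route**

Step 1
Reactants: 1 methyl (3,4-dimethoxyphenyl)acetate; 2 dimethyl carbonate
Product: 3 dimethyl 2-(3,4-dimethoxyphenyl)propanedioate
Conditions: NaH (2.5 equiv), dimethyl carbonate (5 equiv), THF, reflux; then aq. HCl, 0 °C
Reagents that add atoms: none
Why: Claisen-type C-methoxycarbonylation of the ester enolate, driven forward by formation of the doubly stabilised malonate anion.

Step 2
Reactants: 3 dimethyl 2-(3,4-dimethoxyphenyl)propanedioate; 4 3-(chloromethyl)pyridine hydrochloride
Product: 5 dimethyl 2-(3,4-dimethoxyphenyl)-2-(pyridin-3-ylmethyl)propanedioate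
Conditions: NaH (2.2 equiv), DMF, 0 °C → rt
Reagents that add atoms: none
Why: Malonate alkylation (SN2) of the aryl-stabilised tertiary anion by the picolylic chloride, freed from its salt in the flask, should create the still achiral quaternary carbon C6.

Step 3
Reactants: 5 dimethyl 2-(3,4-dimethoxyphenyl)-2-(pyridin-3-ylmethyl)propanedioate
Product: 6 2-(3,4-dimethoxyphenyl)-2-(pyridin-3-ylmethyl)propane-1,3-diol
Conditions: LiAlH4 (2.5 equiv), THF, 0 °C → rt; then H2O, aq. NaOH (Fieser work-up)
Reagents that add atoms: none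
Why: LiAlH4 reduction of both esters to primary alcohols, with pyridine and aryl ethers inert at this temperature.

Step 4
Reactants: 6 2-(3,4-dimethoxyphenyl)-2-(pyridin-3-ylmethyl)propane-1,3-diol
Product: 7 2-(3,4-dimethoxyphenyl)-2-(pyridin-3-ylmethyl)propanedial
Conditions: Dess–Martin periodinane (2.4 equiv), CH2Cl2, 0 °C → rt; filtration through silica, crude product used at once
Reagents that add atoms: none
Why: Dess–Martin oxidation of both neopentyl-type primary alcohols; the dialdehyde has no α-hydrogen and is kept away from aqueous base to avoid deformylation.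

Step 5
Reactants: 7 2-(3,4-dimethoxyphenyl)-2-(pyridin-3-ylmethyl)propanedial
Product: 8 3-[2-(3,4-dimethoxyphenyl)-2-ethenylbut-3-en-1-yl]pyridine
Conditions: Ph3PCH3Br (3 equiv), KOtBu (2.9 equiv), THF, 0 °C; then 7, −78 °C → rt
Reagents that add atoms: methyltriphenylphosphonium bromide, C[P+](c1ccccc1)(c1ccccc1)c1ccccc1.[Br-]
Why: Double Wittig methylenation of the two non-enolisable aldehydes should give the two enantiotopic vinyl groups on C6.

Step 6
Reactants: 8 3-[2-(3,4-dimethoxyphenyl)-2-ethenylbut-3-en-1-yl]pyridine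
Product: 9 (S)-6-(3,4-dimethoxyphenyl)-6-ethenyl-5,6,7,8-tetrahydroquinoline
Conditions: Ni(cod)2 (10 mol %), the appropriate enantiomer of the TADDOL-derived secondary phosphine oxide (cyclic H-phosphonate of trans-2,2-dimethyl-α,α,α′,α′-tetraphenyl-1,3-dioxolane-4,5-dimethanol, 12 mol %), AlMe3 (40 mol %), toluene, 80 °C, sealed tube
Reagents that add atoms: none
Why: Proposed new method: AlMe3 binds the pyridine nitrogen and is tied to nickel through the P–O–Al bridge of the deprotonated phosphine oxide, zerovalent nickel coordinates one vinyl group, the C8a hydrogen passes to the internal alkene carbon C7 (ligand-to-ligand hydrogen transfer) to give a seven-membered 2-pyridyl(primary alkyl)nickel metallacycle, and reductive elimination forms the C8–C8a bond. The closest known reaction type is the nickel/aluminium-catalysed enantioselective intramolecular alkene hydroheteroarylation (C–H annulation) of pyridines, pyridones and azoles, together with phosphine-oxide-bridged nickel/aluminium C2–H alkylation of pyridines; not shown so far are the desymmetrisation of a 3,3-disubstituted penta-1,4-diene and closure at C2 from a tether on C3. The carbocycle (C4a, C5, C6, C7, C8, C8a) closes in the 6-endo, anti-Markovnikov mode, since the 5-exo mode would need a secondary alkylnickel next to the quaternary carbon. The only stereocentre, quaternary C6, arises by desymmetrisation: the chiral ligand decides which of the two enantiotopic vinyl groups enters the hydrogen-transfer and reductive-elimination sequence, and the other vinyl group is kept for the side chain. The step needs C8a over C4 selectivity, which the N–Al–O–P–Ni bridge should secure because it reaches only a C–H bond next to nitrogen, and of the two such bonds only the one flanked by the tether can meet the alkene; the quaternary carbon has no allylic hydrogen, so the alkenes cannot migrate.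

Step 7
Reactants: 9 (S)-6-(3,4-dimethoxyphenyl)-6-ethenyl-5,6,7,8-tetrahydroquinoline
Product: 11 (S)-2-[6-(3,4-dimethoxyphenyl)-5,6,7,8-tetrahydroquinolin-6-yl]ethan-1-ol, via B-alkyl-9-BBN adduct 10 (not isolated)
Conditions: 9-BBN (2.5 equiv), THF, 65 °C; then aq. NaOH, 30 % H2O2, 0 °C → rt
Reagents that add atoms: hydrogen peroxide, OO
Why: Brown hydroboration–oxidation places boron, then oxygen, on the terminal carbon of the neopentyl-type vinyl group (anti-Markovnikov); the excess of borane allows for reversible N→B binding, and C6 is not touched.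

Step 8
Reactants: 11 (S)-2-[6-(3,4-dimethoxyphenyl)-5,6,7,8-tetrahydroquinolin-6-yl]ethan-1-ol
Product: 12 (S)-2-[6-(3,4-dimethoxyphenyl)-5,6,7,8-tetrahydroquinolin-6-yl]ethyl methanesulfonate
Conditions: MsCl (1.3 equiv), Et3N (2 equiv), CH2Cl2, 0 °C; used without storage
Reagents that add atoms: methanesulfonyl chloride, CS(=O)(=O)Cl
Why: Sulfonylation of the primary alcohol gives a leaving group; a bridged intramolecular N-alkylation of the pyridine is geometrically disfavoured.

Step 9
Reactants: 12 (S)-2-[6-(3,4-dimethoxyphenyl)-5,6,7,8-tetrahydroquinolin-6-yl]ethyl methanesulfonate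
Product: 13 (S)-N-{2-[6-(3,4-dimethoxyphenyl)-5,6,7,8-tetrahydroquinolin-6-yl]ethyl}-N-methylformamide (N-formyltortuosamine)
Conditions: N-methylformamide (3 equiv), NaH (2.5 equiv), DMF, 0 °C; then 12, 50 °C
Reagents that add atoms: N-methylformamide, CNC=O
Why: SN2 N-alkylation of the sodium salt of a secondary formamide by the primary mesylate should install the N-methyl and N-formyl groups together.

**Compound list**

1 | methyl (3,4-dimethoxyphenyl)acetate | COC(=O)Cc1ccc(OC)c(OC)c1 | starting material
2 | dimethyl carbonate | COC(=O)OC | starting material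
3 | dimethyl 2-(3,4-dimethoxyphenyl)propanedioate | COC(=O)C(C(=O)OC)c1ccc(OC)c(OC)c1 | intermediate
4 | 3-(chloromethyl)pyridine hydrochloride | ClCc1cccnc1.Cl | starting material
5 | dimethyl 2-(3,4-dimethoxyphenyl)-2-(pyridin-3-ylmethyl)propanedioate | COC(=O)C(Cc1cccnc1)(C(=O)OC)c1ccc(OC)c(OC)c1 | intermediate
6 | 2-(3,4-dimethoxyphenyl)-2-(pyridin-3-ylmethyl)propane-1,3-diol | OCC(CO)(Cc1cccnc1)c1ccc(OC)c(OC)c1 | intermediate
7 | 2-(3,4-dimethoxyphenyl)-2-(pyridin-3-ylmethyl)propanedial | O=CC(C=O)(Cc1cccnc1)c1ccc(OC)c(OC)c1 | intermediate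
8 | 3-[2-(3,4-dimethoxyphenyl)-2-ethenylbut-3-en-1-yl]pyridine | C=CC(C=C)(Cc1cccnc1)c1ccc(OC)c(OC)c1 | intermediate
9 | (S)-6-(3,4-dimethoxyphenyl)-6-ethenyl-5,6,7,8-tetrahydroquinoline | COc1ccc([C@@]2(C=C)CCc3ncccc3C2)cc1OC | intermediate
10 | (S)-6-[2-(9-borabicyclo[3.3.1]nonan-9-yl)ethyl]-6-(3,4-dimethoxyphenyl)-5,6,7,8-tetrahydroquinoline | COc1ccc([C@@]2(CCB3C4CCCC3CCC4)CCc3ncccc3C2)cc1OC | intermediate (not isolated)
11 | (S)-2-[6-(3,4-dimethoxyphenyl)-5,6,7,8-tetrahydroquinolin-6-yl]ethan-1-ol | COc1ccc([C@@]2(CCO)CCc3ncccc3C2)cc1OC | intermediate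
12 | (S)-2-[6-(3,4-dimethoxyphenyl)-5,6,7,8-tetrahydroquinolin-6-yl]ethyl methanesulfonate | COc1ccc([C@@]2(CCOS(C)(=O)=O)CCc3ncccc3C2)cc1OC | intermediate
13 | (S)-N-{2-[6-(3,4-dimethoxyphenyl)-5,6,7,8-tetrahydroquinolin-6-yl]ethyl}-N-methylformamide | COc1ccc([C@@]2(CCN(C)C=O)CCc3ncccc3C2)cc1OC | target

**Count**

Total steps: 9. Longest linear sequence: 9 steps (from 1).

**Steps most likely to fail**

Step 6. What may go wrong: poor discrimination between the enantiotopic vinyl groups, closure at C4 or five-ring closure in place of the wanted closure, or arrest of the catalyst by chelation of the diene. The fallback uses known chemistry, sets out from malonate 3 and comes back to the route at alcohol 11. Compound 3 is alkylated with 2-chloro-3-(chloromethyl)pyridine (NaH, DMF) to dimethyl 2-[(2-chloropyridin-3-yl)methyl]-2-(3,4-dimethoxyphenyl)propanedioate F1. This is reduced with LiBH4 (THF/MeOH) to 2-[(2-chloropyridin-3-yl)methyl]-2-(3,4-dimethoxyphenyl)propane-1,3-diol F2, oxidised with Dess–Martin periodinane to 2-[(2-chloropyridin-3-yl)methyl]-2-(3,4-dimethoxyphenyl)propanedial F3, and methylenated (Ph3PCH3Br, KOtBu) to 2-chloro-3-[2-(3,4-dimethoxyphenyl)-2-ethenylbut-3-en-1-yl]pyridine F4. Both vinyl groups are hydroborated with 9-BBN to the bis(B-alkyl-9-BBN) adduct F5. An intramolecular B-alkyl Suzuki–Miyaura coupling (Pd(OAc)2, SPhos, K3PO4, THF/H2O, 65 °C, high dilution) then forms the same bond at the carbon that carried chlorine and should give the racemic cyclised borane F6. Work-up with NaOH/H2O2 gives racemic 2-[6-(3,4-dimethoxyphenyl)-5,6,7,8-tetrahydroquinolin-6-yl]ethan-1-ol F7. Preparative chromatography on a chiral stationary phase separates the (S)-enantiomer, which is 11. The halogen fixes the site of closure, the hydroboration fixes the ring size, and the separation supplies the configuration.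

Step 4 (with step 5). What may go wrong: loss of a formyl group from the 2,2-disubstituted 1,3-dialdehyde by retro-Claisen-type C–C cleavage during oxidation, work-up or ylide addition. The fallback sets out from diol 6 and comes back at diene 8; it introduces the vinyl groups one after the other and never passes through a 1,3-dialdehyde. Monosilylation (NaH 1 equiv, TBSCl, THF) gives racemic 3-{[tert-butyl(dimethyl)silyl]oxy}-2-(3,4-dimethoxyphenyl)-2-(pyridin-3-ylmethyl)propan-1-ol F8. Dess–Martin oxidation gives 3-{[tert-butyl(dimethyl)silyl]oxy}-2-(3,4-dimethoxyphenyl)-2-(pyridin-3-ylmethyl)propanal F9. Wittig methylenation gives 3-[2-({[tert-butyl(dimethyl)silyl]oxy}methyl)-2-(3,4-dimethoxyphenyl)but-3-en-1-yl]pyridine F10. TBAF in THF gives 2-(3,4-dimethoxyphenyl)-2-(pyridin-3-ylmethyl)but-3-en-1-ol F11. A second Dess–Martin oxidation gives 2-(3,4-dimethoxyphenyl)-2-(pyridin-3-ylmethyl)but-3-enal F12, and a second Wittig methylenation gives 8.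

Step 9. What may go wrong: O-alkylation of the ambident formamide anion, and base-induced elimination of the mesylate back to the alkene. The fallback sets out from mesylate 12 and comes back at target 13; it separates C–N bond formation from formylation. Displacement with a large excess of methylamine (EtOH, sealed tube, 60 °C) should give (S)-2-[6-(3,4-dimethoxyphenyl)-5,6,7,8-tetrahydroquinolin-6-yl]-N-methylethan-1-amine (tortuosamine) F13. N-formylation with ethyl formate at reflux then gives 13.

**Further compounds**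

F1 | step 6 | dimethyl 2-[(2-chloropyridin-3-yl)methyl]-2-(3,4-dimethoxyphenyl)propanedioate | COC(=O)C(Cc1cccnc1Cl)(C(=O)OC)c1ccc(OC)c(OC)c1
F2 | step 6 | 2-[(2-chloropyridin-3-yl)methyl]-2-(3,4-dimethoxyphenyl)propane-1,3-diol | OCC(CO)(Cc1cccnc1Cl)c1ccc(OC)c(OC)c1
F3 | step 6 | 2-[(2-chloropyridin-3-yl)methyl]-2-(3,4-dimethoxyphenyl)propanedial | O=CC(C=O)(Cc1cccnc1Cl)c1ccc(OC)c(OC)c1
F4 | step 6 | 2-chloro-3-[2-(3,4-dimethoxyphenyl)-2-ethenylbut-3-en-1-yl]pyridine | C=CC(C=C)(Cc1cccnc1Cl)c1ccc(OC)c(OC)c1
F5 | step 6 | 3-{4-(9-borabicyclo[3.3.1]nonan-9-yl)-2-[2-(9-borabicyclo[3.3.1]nonan-9-yl)ethyl]-2-(3,4-dimethoxyphenyl)butyl}-2-chloropyridine | COc1ccc(C(CCB2C3CCCC2CCC3)(CCB2C3CCCC2CCC3)Cc2cccnc2Cl)cc1OC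
F6 | step 6 | racemic 6-[2-(9-borabicyclo[3.3.1]nonan-9-yl)ethyl]-6-(3,4-dimethoxyphenyl)-5,6,7,8-tetrahydroquinoline | COc1ccc(C2(CCB3C4CCCC3CCC4)CCc3ncccc3C2)cc1OC
F7 | step 6 | racemic 2-[6-(3,4-dimethoxyphenyl)-5,6,7,8-tetrahydroquinolin-6-yl]ethan-1-ol | COc1ccc(C2(CCO)CCc3ncccc3C2)cc1OC
F8 | step 4 | racemic 3-{[tert-butyl(dimethyl)silyl]oxy}-2-(3,4-dimethoxyphenyl)-2-(pyridin-3-ylmethyl)propan-1-ol | CC(C)(C)[Si](C)(C)OCC(CO)(Cc1cccnc1)c1ccc(OC)c(OC)c1
F9 | step 4 | racemic 3-{[tert-butyl(dimethyl)silyl]oxy}-2-(3,4-dimethoxyphenyl)-2-(pyridin-3-ylmethyl)propanal | CC(C)(C)[Si](C)(C)OCC(C=O)(Cc1cccnc1)c1ccc(OC)c(OC)c1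
F10 | step 4 | racemic 3-[2-({[tert-butyl(dimethyl)silyl]oxy}methyl)-2-(3,4-dimethoxyphenyl)but-3-en-1-yl]pyridine | CC(C)(C)[Si](C)(C)OCC(C=C)(Cc1cccnc1)c1ccc(OC)c(OC)c1
F11 | step 4 | racemic 2-(3,4-dimethoxyphenyl)-2-(pyridin-3-ylmethyl)but-3-en-1-ol | OCC(C=C)(Cc1cccnc1)c1ccc(OC)c(OC)c1
F12 | step 4 | racemic 2-(3,4-dimethoxyphenyl)-2-(pyridin-3-ylmethyl)but-3-enal | O=CC(C=C)(Cc1cccnc1)c1ccc(OC)c(OC)c1
F13 | step 9 | (S)-2-[6-(3,4-dimethoxyphenyl)-5,6,7,8-tetrahydroquinolin-6-yl]-N-methylethan-1-amine | COc1ccc([C@@]2(CCNC)CCc3ncccc3C2)cc1OC
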